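The ten-membered ring is opened between the ester-bearing carbinol carbon C1 and the isopropyl-bearing carbon C10. With the isopropyl group read as a hydrogenated isopropenyl group, this vicinal C1(O)–C10 pair of the (Z,Z)-cyclodeca-2,6-diene is a homoallylic alcohol. The key step is therefore an enantioselective, chromium-catalysed Nozaki-Hiyama allylation that cyclises an achiral open chain, (2Z,6Z,10E)-12-chlorofarnesal, whose two Z alkenes fold it. In one operation it forms C1–C10, closes the carbocycle and sets both stereocentres (trans), whatever the geometry of the allylic chloride. Hydrogenation of the isopropenyl group and a Mitsunobu esterification with unprotected vanillic acid, inverting C1, give the cis ester.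

Key step: step 7

Remark: the SMILES is read literally, so both ring alkenes are Z (ring carbons cis on each double bond) and the target is the (1R,2Z,6Z,10S) isomer with O and isopropyl on the same ring face. C1 to C10 of the open chain carry the same numbers in the ring.

Step 1
Reactants: 1 nerol [(2Z)-3,7-dimethylocta-2,6-dien-1-ol]
Product: 2 neryl bromide [(2Z)-1-bromo-3,7-dimethylocta-2,6-diene]
Conditions: PBr3 (0.4 equiv), Et2O, −10 °C, used crude
Reagents that add atoms: phosphorus tribromide, BrP(Br)Br
Why: Conversion of a primary allylic alcohol into the bromide with PBr3 runs through a phosphite ester and SN2 attack of bromide at low temperature, so that the 2Z alkene should be kept and ionisation of the neryl system (cyclisation, transposition) avoided.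

Step 2
Reactants: 2 neryl bromide; 3 propyne; 4 N-methoxy-N-methylcarbamoyl chloride
Product: 7 (6Z)-N-methoxy-N,7,11-trimethyldodeca-6,10-dien-2-ynamide, via 1,3-dilithiopropyne 5 (not isolated), via lithium acetylide 6 (not isolated)
Conditions: 3, n-BuLi (2 equiv), TMEDA, Et2O/hexane, −78 to 0 °C; 2, −78 °C to rt; then 4, THF, −78 °C
Reagents that add atoms: none
Why: Propargylation of an allylic halide with 1,3-dilithiopropyne takes place by SN2 at the more nucleophilic sp3 carbon without allylic transposition or loss of the Z geometry, and the lithium acetylide 6 that remains is C-acylated in the same flask by the carbamoyl chloride to the N-methoxy-N-methylamide.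

Step 3
Reactants: 7 (6Z)-N-methoxy-N,7,11-trimethyldodeca-6,10-dien-2-ynamide
Product: 9 (2Z,6Z)-N-methoxy-N,3,7,11-tetramethyldodeca-2,6,10-trienamide, via alkenylcuprate 8 (not isolated)
Conditions: Me2CuLi (from MeLi and CuI, 1.3 equiv), THF, −78 °C; sat. aq. NH4Cl at −78 °C
Reagents that add atoms: lithium dimethylcuprate, [Li+].C[Cu-]C
Why: Conjugate addition of a lithium dialkylcuprate to an acetylenic carbonyl compound is a syn-carbocupration, so methyl and copper end up cis in alkenylcuprate 8, and protonation with retention at −78 °C should give the 2Z alkene with the chain cis to the carbonyl group.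

Step 4
Reactants: 9 (2Z,6Z)-N-methoxy-N,3,7,11-tetramethyldodeca-2,6,10-trienamide
Product: 10 (2Z,6Z,10E)-12-hydroxy-N-methoxy-N,3,7,11-tetramethyldodeca-2,6,10-trienamide
Conditions: SeO2 (0.2 equiv), t-BuOOH (2.5 equiv), salicylic acid (0.1 equiv), CH2Cl2, 0 °C to rt, stopped at partial conversion
Reagents that add atoms: tert-butyl hydroperoxide, CC(C)(C)OO
Why: The Riley allylic oxidation (ene reaction followed by a [2,3]-sigmatropic shift) prefers the most electron-rich and least hindered trisubstituted alkene, the isopropylidene end, and delivers the E allylic alcohol, while the amide-conjugated 2-alkene is deactivated.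

Step 5
Reactants: 10 (2Z,6Z,10E)-12-hydroxy-N-methoxy-N,3,7,11-tetramethyldodeca-2,6,10-trienamide
Product: 12 (2Z,6Z,10E)-12-chloro-N-methoxy-N,3,7,11-tetramethyldodeca-2,6,10-trienamide, via alkoxysulfonium chloride 11 (not isolated)
Conditions: NCS, Me2S, CH2Cl2, −30 to 0 °C
Reagents that add atoms: N-chlorosuccinimide, O=C1CCC(=O)N1Cl
Why: In the Corey-Kim chlorination chloride displaces dimethyl sulfoxide from alkoxysulfonium salt 11 by SN2 at the primary allylic carbon under almost neutral conditions, without allylic transposition and without harm to the amide or the Z alkenes.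

Step 6
Reactants: 12 (2Z,6Z,10E)-12-chloro-N-methoxy-N,3,7,11-tetramethyldodeca-2,6,10-trienamide
Product: 14 (2Z,6Z,10E)-12-chloro-3,7,11-trimethyldodeca-2,6,10-trienal, via aluminium hemiaminal 13 (not isolated)
Conditions: i-Bu2AlH (1.2 equiv), THF, −78 °C; aq. potassium sodium tartrate
Reagents that add atoms: none
Why: Hydride reduction of an N-methoxy-N-methylamide stops at the chelated aluminium hemiaminal 13, which releases the aldehyde only on work-up, so that the Z-enal should be obtained without over-reduction or isomerisation and the allylic chloride survives at −78 °C.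

Step 7
Reactants: 14 (2Z,6Z,10E)-12-chloro-3,7,11-trimethyldodeca-2,6,10-trienal
Product: 17 (1R,2Z,6Z,10S)-3,7-dimethyl-10-(prop-1-en-2-yl)cyclodeca-2,6-dien-1-ol, via allylchromium species 15 (not isolated), via trimethylsilyl ether 16 (not isolated)
Conditions: CrCl2 (20 mol %), 1,8-bis[(4S)-4-isopropyl-4,5-dihydro-1,3-oxazol-2-yl]-3,6-diphenyl-9H-carbazole (24 mol %), i-Pr2NEt (60 mol %), Mn (3 equiv), Me3SiCl (2 equiv), THF, 25 °C, 14 added by syringe pump over 24 h (final 3 mM); then K2CO3, MeOH, 0 °C
Reagents that add atoms: none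
Why: Divalent chromium reduces only the allylic C–Cl bond of 14 (two one-electron steps) to allylchromium species 15, which adds through its γ-carbon to the chromium-bound aldehyde in a six-membered chair; Me3SiCl then frees the metal as silyl ether 16 and Mn returns trivalent to divalent chromium. This is the catalytic enantioselective Nozaki-Hiyama allylation, and its intramolecular form, the chromium-mediated closure of ω-(haloallyl) enals to ten-membered carbocycles, is an established reaction type. The carbocycle closes in the 10-exo-trig mode at the carbonyl group and by SE2′ at the allyl unit, so that the former C11 and C12 stay outside the ring as the isopropenyl group. C1 is controlled by the C2-symmetric tridentate ligand on chromium, which should leave the Si face of the aldehyde open, and C10 by the chair, in which the (E)-allyl complex places both arms of the tether (C2 and C9) equatorial and so gives the anti adduct, the trans-1,10 relation. Because the σ-allyl complexes equilibrate faster than they add, the 10E and 10Z chlorides and their allylic regioisomers all funnel into this one transition state. The step needs closure to outrun oligomerisation and 1,2- to outrun 1,4-addition: the two Z alkenes act as turns that bring C1 and C10 together and lead to a little-strained (Z,Z)-cyclodecadiene, slow addition keeps 14 dilute, and allylchromium reagents attack enals at the carbonyl carbon.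

Step 8
Reactants: 17 (1R,2Z,6Z,10S)-3,7-dimethyl-10-(prop-1-en-2-yl)cyclodeca-2,6-dien-1-ol
Product: 18 (1S,2Z,6Z,10S)-3,7-dimethyl-10-(propan-2-yl)cyclodeca-2,6-dien-1-ol
Conditions: RhCl(PPh3)3 (5 mol %), H2 (1 atm), toluene/EtOH, rt
Reagents that add atoms: none
Why: Homogeneous hydrogenation with RhCl(PPh3)3 discriminates alkenes by substitution, so the 1,1-disubstituted isopropenyl group should be saturated while the two trisubstituted ring alkenes stay, and no stereocentre is touched (the descriptor of C1 changes from R to S only because the priorities change).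

Step 9
Reactants: 18 (1S,2Z,6Z,10S)-3,7-dimethyl-10-(propan-2-yl)cyclodeca-2,6-dien-1-ol; 19 vanillic acid (4-hydroxy-3-methoxybenzoic acid)
Product: 21 (1R,2Z,6Z,10S)-3,7-dimethyl-10-(propan-2-yl)cyclodeca-2,6-dien-1-yl 4-hydroxy-3-methoxybenzoate, via alkoxyphosphonium vanillate 20 (not isolated)
Conditions: PPh3 (1.2 equiv), DIAD (1.2 equiv), THF, 0 °C to rt
Reagents that add atoms: none
Why: In the Mitsunobu esterification only the carboxylic acid, far more acidic than the phenol, is deprotonated, and the carboxylate displaces triphenylphosphine oxide from alkoxyphosphonium salt 20 by SN2 with inversion at the allylic carbon C1 (S to R), which turns the trans into the required cis-1,10 relation while C10 is untouched.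

Compound list
1 | nerol, (2Z)-3,7-dimethylocta-2,6-dien-1-ol | CC(C)=CCC/C(C)=C\CO | starting material
2 | neryl bromide, (2Z)-1-bromo-3,7-dimethylocta-2,6-diene | CC(C)=CCC/C(C)=C\CBr | intermediate
3 | propyne | CC#C | starting material
4 | N-methoxy-N-methylcarbamoyl chloride | CON(C)C(=O)Cl | starting material
5 | 1,3-dilithiopropyne (not isolated) | [Li]CC#C[Li] | intermediate
6 | lithium (5Z)-6,10-dimethylundeca-5,9-dien-1-yn-1-ide (not isolated) | CC(C)=CCC/C(C)=C\CCC#C[Li] | intermediate
7 | (6Z)-N-methoxy-N,7,11-trimethyldodeca-6,10-dien-2-ynamide | CC(C)=CCC/C(C)=C\CCC#CC(=O)N(C)OC | intermediate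
8 | lithium methyl(alkenyl)cuprate from syn-addition to 7, copper at C2 cis to the new C3 methyl group (not isolated) | CC(C)=CCC/C(C)=C\CC/C(C)=C(\C(=O)N(C)OC)[Cu-]C.[Li+] | intermediate
9 | (2Z,6Z)-N-methoxy-N,3,7,11-tetramethyldodeca-2,6,10-trienamide | CC(C)=CCC/C(C)=C\CC/C(C)=C\C(=O)N(C)OC | intermediate
10 | (2Z,6Z,10E)-12-hydroxy-N-methoxy-N,3,7,11-tetramethyldodeca-2,6,10-trienamide | OC/C(C)=C/CC/C(C)=C\CC/C(C)=C\C(=O)N(C)OC | intermediate
11 | dimethyl(alkoxy)sulfonium chloride of 10 (not isolated) | C[S+](C)OC/C(C)=C/CC/C(C)=C\CC/C(C)=C\C(=O)N(C)OC.[Cl-] | intermediate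
12 | (2Z,6Z,10E)-12-chloro-N-methoxy-N,3,7,11-tetramethyldodeca-2,6,10-trienamide | ClC/C(C)=C/CC/C(C)=C\CC/C(C)=C\C(=O)N(C)OC | intermediate
13 | O-diisobutylaluminium hemiaminal of 14 (not isolated) | ClC/C(C)=C/CC/C(C)=C\CC/C(C)=C\C(O[Al](CC(C)C)CC(C)C)N(C)OC | intermediate
14 | (2Z,6Z,10E)-12-chloro-3,7,11-trimethyldodeca-2,6,10-trienal | ClC/C(C)=C/CC/C(C)=C\CC/C(C)=C\C=O | intermediate
15 | (2Z,6Z,10E)-σ-allyl complex of trivalent chromium at C12, drawn as the dichloride without the chiral ligand (not isolated) | Cl[Cr](Cl)C/C(C)=C/CC/C(C)=C\CC/C(C)=C\C=O | intermediate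
16 | trimethylsilyl ether of 17 (not isolated) | C[Si](C)(C)O[C@@H]1/C=C(/C)CC/C=C(/C)CC[C@H]1C(C)=C | intermediate
17 | (1R,2Z,6Z,10S)-3,7-dimethyl-10-(prop-1-en-2-yl)cyclodeca-2,6-dien-1-ol (OH and isopropenyl trans) | O[C@@H]1/C=C(/C)CC/C=C(/C)CC[C@H]1C(C)=C | intermediate
18 | (1S,2Z,6Z,10S)-3,7-dimethyl-10-(propan-2-yl)cyclodeca-2,6-dien-1-ol (OH and isopropyl trans) | O[C@@H]1/C=C(/C)CC/C=C(/C)CC[C@H]1C(C)C | intermediate
19 | vanillic acid, 4-hydroxy-3-methoxybenzoic acid | COc1cc(C(=O)O)ccc1O | starting material
20 | triphenyl(alkoxy)phosphonium vanillate of 18 (not isolated) | c1ccccc1[P+](c1ccccc1)(c1ccccc1)O[C@@H]2/C=C(/C)CC/C=C(/C)CC[C@H]2C(C)C.COc1cc(C(=O)[O-])ccc1O | intermediate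
21 | (1R,2Z,6Z,10S)-3,7-dimethyl-10-(propan-2-yl)cyclodeca-2,6-dien-1-yl 4-hydroxy-3-methoxybenzoate | COc1cc(C(=O)O[C@H]2/C=C(/C)CC/C=C(/C)CC[C@H]2C(C)C)ccc1O | target

Total step count: 9. Longest linear sequence: 9 steps, from nerol 1.

Steps most likely to fail

Step 7. The ligand sphere may discriminate the two aldehyde faces less well once the allyl unit and the aldehyde are tied in one chain. The sense of induction also has to be confirmed, and the antipodal ligand is equally accessible. Oligomerisation may compete with closure. The fallback sets out from 14 and comes back at 17.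
- 1,2-Reduction of 14 with NaBH4 and CeCl3·7H2O in MeOH gives (2Z,6Z,10E)-12-chloro-3,7,11-trimethyldodeca-2,6,10-trien-1-ol F1.
- NaH in THF under high dilution closes, by an intramolecular Williamson reaction, the 13-membered diallylic ether (3Z,7Z,11E)-4,8,12-trimethyl-1-oxacyclotrideca-3,7,11-triene F2.
- Deprotonation of the OCH2 group next to the Z alkene with t-BuLi and a chiral bis(oxazoline) ligand at −78 °C triggers a transannular [2,3]-Wittig ring contraction.
- This forms the same C1–C10 bond. The E allyl ether unit again leads to the trans alcohol 17.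

Step 9. Substitution at the hindered carbinol carbon next to the isopropyl group may be slow. Elimination to a conjugated diene, SN2′ attack, or acyl transfer with retention could then take over. The fallback sets out from 18 and comes back at 21.
- Dess-Martin oxidation gives (2Z,6Z,10S)-3,7-dimethyl-10-(propan-2-yl)cyclodeca-2,6-dien-1-one F3.
- 1,2-Reduction with LiBH(s-Bu)3 in THF at −78 °C should approach the carbonyl group from the face opposite the isopropyl group. It should give (1R,2Z,6Z,10S)-3,7-dimethyl-10-(propan-2-yl)cyclodeca-2,6-dien-1-ol F4.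
- Carbodiimide esterification (EDC, DMAP, CH2Cl2) with commercial 4-acetoxy-3-methoxybenzoic acid keeps C1. It gives (1R,2Z,6Z,10S)-3,7-dimethyl-10-(propan-2-yl)cyclodeca-2,6-dien-1-yl 4-acetoxy-3-methoxybenzoate F5.
- Brief methanolysis of the aryl acetate (K2CO3, MeOH, 0 °C) gives 21.

Step 4. Site selectivity between the terminal and the internal trisubstituted alkene may be poor, and over-oxidation to the enal may lower the throughput. The fallback sets out from 9 and comes back at 12.
- NBS in aqueous THF functionalises the terminal alkene to rac-(2Z,6Z)-10-bromo-11-hydroxy-N-methoxy-N,3,7,11-tetramethyldodeca-2,6-dienamide F6.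
- K2CO3 in MeOH closes rac-(2Z,6Z)-9-(3,3-dimethyloxiran-2-yl)-N-methoxy-N,3,7-trimethylnona-2,6-dienamide F7.
- Al(Oi-Pr)3 in hot toluene isomerises the epoxide to rac-(2Z,6Z)-10-hydroxy-N-methoxy-N,3,7,11-tetramethyldodeca-2,6,11-trienamide F8.
- SOCl2 in Et2O at 0 °C transposes this alcohol (SNi′) to the primary E allylic chloride 12.

Further compounds
F1 | step 7 | (2Z,6Z,10E)-12-chloro-3,7,11-trimethyldodeca-2,6,10-trien-1-ol | ClC/C(C)=C/CC/C(C)=C\CC/C(C)=C\CO
F2 | step 7 | (3Z,7Z,11E)-4,8,12-trimethyl-1-oxacyclotrideca-3,7,11-triene | O1C/C=C(/C)CC/C=C(/C)CC/C=C(\C)C1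
F3 | step 9 | (2Z,6Z,10S)-3,7-dimethyl-10-(propan-2-yl)cyclodeca-2,6-dien-1-one | O=C1/C=C(/C)CC/C=C(/C)CC[C@H]1C(C)C
F4 | step 9 | (1R,2Z,6Z,10S)-3,7-dimethyl-10-(propan-2-yl)cyclodeca-2,6-dien-1-ol | O[C@H]1/C=C(/C)CC/C=C(/C)CC[C@H]1C(C)C
F5 | step 9 | (1R,2Z,6Z,10S)-3,7-dimethyl-10-(propan-2-yl)cyclodeca-2,6-dien-1-yl 4-acetoxy-3-methoxybenzoate | COc1cc(C(=O)O[C@H]2/C=C(/C)CC/C=C(/C)CC[C@H]2C(C)C)ccc1OC(C)=O
F6 | step 4 | rac-(2Z,6Z)-10-bromo-11-hydroxy-N-methoxy-N,3,7,11-tetramethyldodeca-2,6-dienamide | CC(C)(O)C(Br)CC/C(C)=C\CC/C(C)=C\C(=O)N(C)OC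
F7 | step 4 | rac-(2Z,6Z)-9-(3,3-dimethyloxiran-2-yl)-N-methoxy-N,3,7-trimethylnona-2,6-dienamide | CC1(C)OC1CC/C(C)=C\CC/C(C)=C\C(=O)N(C)OC
F8 | step 4 | rac-(2Z,6Z)-10-hydroxy-N-methoxy-N,3,7,11-tetramethyldodeca-2,6,11-trienamide | C=C(C)C(O)CC/C(C)=C\CC/C(C)=C\C(=O)N(C)OC
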